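## Structural features

- The target 20 is a 1-aryltetralin. Ring A is a guaiacol-type arene (OMe on C6, OH on C7) fused through C4a–C8a to ring B, a cyclohexane. Ring B carries a 4-hydroxy-3-methoxyphenyl group on C1, a methyl ester on C2, a hydroxymethyl group on C3 and an unsubstituted methylene at C4.
- C1, C2 and C3 are contiguous stereocentres of configuration (1R,2S,3S). Aryl/ester and ester/hydroxymethyl are both trans, so all three substituents can sit equatorially.
- Fragile groups are the two free phenols (C1–H is doubly benzylic and para to oxygen donors, so oxidants can lead to quinone methides), the γ-hydroxy ester (lactonisation to a trans-fused lactone under acid or base) and C2–H (α to the ester).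
- The real difficulty is twofold. The stereotriad must be set in absolute terms, and C1 cannot be corrected once made. The two guaiacyl units are nearly identical, yet ring A needs its OMe and OH in a fixed order relative to C4a and C8a.
- The key step exploits the vicinal C6–OMe/C7–OH pair and the fusion bond C4a–C8a. If C4 is temporarily a ketone, C4a=C8a is an enone alkene onto which a 1,2-dimethoxy-3-silyloxybutadiene can be annulated. C5–C8 and both oxygens then arrive in one regiodefined operation, the terminal methoxy group of the diene serving as the leaving group for aromatisation.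
- The auxiliary C4 carbonyl ends up benzylic and para to the new C7 hydroxyl, so it can be removed by hydrogenolysis together with the O-benzyl groups.

## Logic of the disconnections

**20 to 19.** No skeletal bond is cut. The C4 methylene is traced back to a carbonyl, and the pendant phenolic O–H and the primary O–H to O–benzyl bonds. The carbonyl turns C4a–C8a into an enone bond for the next retron, and the two hydroxyls must be masked during an oxidative aromatisation. The gain is an activated ring B. The forward step must cleave two benzyl ethers and one aryl ketone without lactonising the γ-hydroxy ester or disturbing C3.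

**19 to 11 and 16.** C4a–C5 and C8–C8a are cut, with formal return of methanol and two hydrogens. These bonds are chosen because the alkene of 11 is polarised by the C4 ketone and 16 by its oxygen substituents, so only one orientation is expected. Ring A disappears completely, leaving a monocyclic enone with the three stereocentres and a four-carbon diene. The forward step needs an acid-compatible substrate, no base, and an oxidant that stops at the arene.

**16 to 15 to 12 and 13.** The O–Si bond is cut first, giving the β-methoxy enone 15. Then the bond between the methoxy-bearing carbon and the former formyl carbon, and the enol O–CH3 bond, are cut. This reduces the diene to two commodity C3 and C1 units. The forward condensation must occur at the methoxy-bearing methylene of 12, and methylation must occur on oxygen.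

**11 to 10 to 9 to 8.** These are functional group changes only: the C4 ketone to an allylic alcohol, that alcohol to its silyl ether, and the primary benzyl ether to the free alcohol. The purpose is to reach a cyclohexene with an allylic oxygen at C4 and a one-carbon oxygenated substituent at C3, which is a Diels–Alder retron. The forward steps must avoid base throughout, because 11 is a β-alkoxy ketone.

**8 to 7 to 5 and 6.** The primary alcohol is traced to the aldehyde 7, and then C1–C2 and C3–C4 are cut. All three permanent stereocentres, and the transient one at C4, arise from two achiral components under catalyst control. The forward cycloaddition must join the aryl-bearing diene terminus to the ester-bearing carbon, proceed endo with respect to the activated aldehyde, and be face-selective.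

**5 to 4 to 2 and 3 to 1.** The O–Si bond of the dienol ether is cut with a shift of the double bonds, giving enal 4. The C2=C3 alkene of 4 is cut in the metathesis sense into allylarene 2 and enal 3, and finally the aryl O–benzyl bond is cut. The aryl C3 unit of 1 is used intact. The forward steps need E-selective metathesis and γ-deprotonation to the (1E,3E) dienol ether.

## Other disconnections considered

**Alternative 1: nitrile oxide cycloaddition.**
- Cut: C3–C4 and the CH2–O bond of a fused isoxazoline, so ring B is closed last from the open-chain diaryl aldoxime A1.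
- Forward step: NaOCl converts the aldoxime of A1 into a nitrile oxide, which should add intramolecularly to the vinyl group on C2 to give the all-trans isoxazoline A2.
- In favour: ring A is bought as an arene, so there is no regiochemical question in ring A and no oxidative aromatisation; on this point it is better than the chosen plan. The isoxazoline delivers the C3 carbon at the right oxidation level and masks the primary alcohol without a protecting-group step, which is also better.
- Against: A1 must already hold C1 and C2 as an acyclic pair, which needs its own asymmetric synthesis. Its C2–H is α to an ester and allylic, so it is prone to epimerisation or conjugation under basic hypochlorite. C3 is set only by substrate control in the cyclisation.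
- Comparison: after N–O cleavage a C4 carbonyl still has to be removed, so the endgame is equal to the chosen plan. The chosen plan sets three centres in one catalytic step, which is shorter and more reliable than making A1 and then relying on 1,2-induction.

**Alternative 2: rhodium arylative annulation.**
- Cut: C8a–C1 and C2–C3, giving the ring A boronate A3 (with a tethered tert-butyl enoate) and the aryl propiolate A4.
- Forward step: with [Rh(OH)(cod)]2 (monovalent rhodium) and a chiral ligand, the aryl rhodium from A3 should add across A4 with aryl to C1, and the alkenyl rhodium should then add to the enoate at C3, giving dihydronaphthalene A5.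
- In favour: it is the most convergent of the four plans. Both arenes enter intact, ring B forms in one catalytic event, and C3 is set by the catalyst in the ring-forming step. On convergence it is better than the chosen plan; on ring A regiochemistry it is equal or better.
- Against: the C3 side chain of A5 is CH2CO2tBu, one carbon longer than the required CH2OH, so a degradative one-carbon excision would be needed. C1 and C2 are still sp2 and must be set by reducing a tetrasubstituted, aryl-conjugated alkene under substrate control relative to C3, followed by C2 epimerisation. Hydrogenation for that purpose would clash with the benzyl ethers.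
- Comparison: the chosen plan obtains all three centres with the correct carbon count in one cycloaddition. Alternative 2 wins the ring-forming step but loses clearly on the steps after it.

**Alternative 3: o-quinodimethane Diels–Alder.**
- Cut: C1–C2 and C3–C4, giving the 1-aryl dihydrobenzo[c]thiophene dioxide A6 and the menthyloxybutenolide A7. The configuration drawn for the adduct implies the (1S,2R,5S)-menthyl series.
- Forward step: thermal loss of SO2 from A6 should give the (E)-aryl o-quinodimethane, which should add endo to A7 on the face anti to the menthyloxy group, giving the all-cis lactone acetal A8.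
- In favour: ring B is built directly on an intact ring A with C1 and C3 correct and no oxygen at C4, so no deoxygenation is needed; this is better than the chosen plan. The step is uncatalysed and auxiliary-controlled, equal in stereocentre count to the organocatalytic step used here.
- Against: C2 is formed cis to the aryl group and must be inverted. In the cis-fused lactone that is contra-thermodynamic, so the lactone must be opened, the acetal carbon reduced to CH2OH and the acid esterified before base epimerisation. The open cis hydroxy ester can then relactonise, which is a thermodynamic sink. The auxiliary is stoichiometric and A6 needs several steps.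
- Comparison: alternative 3 is better on the C4 oxidation state and on ring A. The chosen plan is better on the C2 configuration, which is correct from the outset, and needs no epimerisation anywhere.

Key step: step 10

Assumption: 5 is used as its (1E,3E) isomer, and the E-iminium ion from 6 and the (5S)-imidazolidinone is taken to expose the Si face of the aldehyde α-carbon, as in its usual cycloadditions; if the opposite sense were found, the (5R)-catalyst would be used.

## Route

Step 1
Reactants: 1 eugenol (4-allyl-2-methoxyphenol)
Product: 2 4-allyl-1-(benzyloxy)-2-methoxybenzene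
Conditions: BnBr, K2CO3, acetone, reflux
Reagents that add atoms: benzyl bromide, BrCc1ccccc1
Why: Williamson ether synthesis on the phenoxide. The benzyl ether keeps the pendant phenol masked through the oxidative aromatisation and falls off in the final hydrogenolysis.

Step 2
Reactants: 2 4-allyl-1-(benzyloxy)-2-methoxybenzene, 3 (E)-but-2-enal (crotonaldehyde)
Product: 4 (E)-4-[4-(benzyloxy)-3-methoxyphenyl]but-2-enal
Conditions: 3 (4 equiv), second-generation Hoveyda–Grubbs catalyst RuCl2(H2IMes)(=CH-C6H4-2-OiPr) (2 mol %), 1,4-benzoquinone (10 mol %), CH2Cl2, 40 °C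
Reagents that add atoms: none
Why: Olefin cross-metathesis between a reactive allylarene and an electron-poor enal, driven by loss of propene and expected to give the E enal. Benzoquinone suppresses migration of the allyl double bond into conjugation.

Step 3
Reactants: 4 (E)-4-[4-(benzyloxy)-3-methoxyphenyl]but-2-enal
Product: 5 {[(1E,3E)-4-[4-(benzyloxy)-3-methoxyphenyl]buta-1,3-dien-1-yl]oxy}tri(propan-2-yl)silane
Conditions: iPr3SiOTf, Et3N, CH2Cl2, −78 → 0 °C
Reagents that add atoms: triisopropylsilyl trifluoromethanesulfonate, CC(C)[Si](OS(=O)(=O)C(F)(F)F)(C(C)C)C(C)C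
Why: Soft enolisation: O-silylation of the enal followed by removal of the benzylic, allylic γ-proton gives the silyl dienol ether, and conjugation with the arene favours the (1E,3E) isomer. The bulky silyl group is chosen so that the dienol ether tolerates the aqueous acidic medium of step 4.

Step 4
Reactants: 5 {[(1E,3E)-4-[4-(benzyloxy)-3-methoxyphenyl]buta-1,3-dien-1-yl]oxy}tri(propan-2-yl)silane, 6 methyl (E)-4-oxobut-2-enoate
Product: 8 methyl (1S,2R,5S,6S)-2-[4-(benzyloxy)-3-methoxyphenyl]-6-(hydroxymethyl)-5-{[tri(propan-2-yl)silyl]oxy}cyclohex-3-ene-1-carboxylate, via aldehyde cycloadduct 7 (not isolated)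
Conditions: 6 (1.5 equiv), (5S)-5-benzyl-2,2,3-trimethylimidazolidin-4-one·CF3CO2H (20 mol %), CH3CN–H2O (95:5), −20 °C; then EtOH, NaBH4, 0 °C
Reagents that add atoms: none
Why: Iminium-ion catalysed Diels–Alder reaction: the silyloxy group makes the aryl-bearing terminus of 5 the nucleophilic end, which bonds to the iminium β-carbon (the ester-bearing carbon, future C2), so the oxygen-bearing terminus bonds to the α-carbon (future C3). The E dienophile fixes C2/C3 trans, the endo position of the iminium group places CHO, aryl and silyloxy groups cis (hence aryl trans to ester), and the benzyl group of the (5S)-catalyst shields the Re face of the α-carbon so that the diene adds to its Si face, which corresponds to (1R,2S,3S) in target numbering. In-flask NaBH4 reduction of the aldehyde (ester untouched) removes the β-silyloxy aldehyde before it can epimerise at C3 or eliminate silanol.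

Step 5
Reactants: 8 methyl (1S,2R,5S,6S)-2-[4-(benzyloxy)-3-methoxyphenyl]-6-(hydroxymethyl)-5-{[tri(propan-2-yl)silyl]oxy}cyclohex-3-ene-1-carboxylate
Product: 9 methyl (1S,2R,5S,6S)-2-[4-(benzyloxy)-3-methoxyphenyl]-6-[(benzyloxy)methyl]-5-{[tri(propan-2-yl)silyl]oxy}cyclohex-3-ene-1-carboxylate
Conditions: BnOC(=NH)CCl3 (1.5 equiv), TfOH (5 mol %), CH2Cl2–cyclohexane (1:2), 0 °C → rt
Reagents that add atoms: benzyl 2,2,2-trichloroacetimidate, N=C(OCc1ccccc1)C(Cl)(Cl)Cl
Why: Acid-catalysed benzyl transfer from the trichloroacetimidate to the primary alcohol. No alkoxide is formed, so neither lactonisation onto the neighbouring ester nor silyl migration from the cis C4 oxygen is triggered.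

Step 6
Reactants: 9 methyl (1S,2R,5S,6S)-2-[4-(benzyloxy)-3-methoxyphenyl]-6-[(benzyloxy)methyl]-5-{[tri(propan-2-yl)silyl]oxy}cyclohex-3-ene-1-carboxylate
Product: 10 methyl (1S,2R,5S,6S)-2-[4-(benzyloxy)-3-methoxyphenyl]-6-[(benzyloxy)methyl]-5-hydroxycyclohex-3-ene-1-carboxylate
Conditions: Bu4NF, AcOH (1:1), THF, 0 °C → rt
Reagents that add atoms: none
Why: Fluoride-induced cleavage of the silyl ether, driven by the Si–F bond. Buffering with acetic acid keeps the medium non-basic, so C2 (α to the ester) is not epimerised.

Step 7
Reactants: 10 methyl (1S,2R,5S,6S)-2-[4-(benzyloxy)-3-methoxyphenyl]-6-[(benzyloxy)methyl]-5-hydroxycyclohex-3-ene-1-carboxylate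
Product: 11 methyl (1S,2R,6S)-2-[4-(benzyloxy)-3-methoxyphenyl]-6-[(benzyloxy)methyl]-5-oxocyclohex-3-ene-1-carboxylate
Conditions: Dess–Martin periodinane (1.2 equiv), CH2Cl2, 0 °C → rt
Reagents that add atoms: none
Why: Dess–Martin oxidation of the secondary allylic alcohol to the enone under neutral to weakly acidic conditions. Without base the β-benzyloxy ketone cannot eliminate benzyl alcohol, and C3 (now α to the ketone) and C1 (γ to it) keep their configuration.

Step 8
Reactants: 12 methoxyacetone (1-methoxypropan-2-one), 13 methyl formate
Product: 15 (Z)-3,4-dimethoxybut-3-en-2-one, via sodium formyl enolate 14 (not isolated)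
Conditions: NaOMe, THF, 0 °C → rt; then Me2SO4, DMF, 0 °C → rt
Reagents that add atoms: dimethyl sulfate, COS(=O)(=O)OC
Why: Crossed Claisen condensation at the more acidic methoxy-bearing methylene, driven by formation of the stabilised β-oxo enolate 14. The hard electrophile Me2SO4 then methylates the enolate on oxygen, and the isomer with the terminal OMe anti to the acetyl group (Z) is the expected stable form.

Step 9
Reactants: 15 (Z)-3,4-dimethoxybut-3-en-2-one
Product: 16 (1Z)-1,2-dimethoxy-3-(trimethylsilyloxy)buta-1,3-diene
Conditions: Me3SiOTf, Et3N, Et2O, 0 °C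
Reagents that add atoms: trimethylsilyl trifluoromethanesulfonate, C[Si](C)(C)OS(=O)(=O)C(F)(F)F
Why: Soft enolisation and O-silylation of a β-methoxy enone at its methyl group, the only enolisable position. The C1=C2 geometry of 15 is carried over, leaving the terminal OMe outward as required for cycloaddition.

Step 10
Reactants: 11 methyl (1S,2R,6S)-2-[4-(benzyloxy)-3-methoxyphenyl]-6-[(benzyloxy)methyl]-5-oxocyclohex-3-ene-1-carboxylate, 16 (1Z)-1,2-dimethoxy-3-(trimethylsilyloxy)buta-1,3-diene
Product: 19 methyl (1R,2S,3S)-1-[4-(benzyloxy)-3-methoxyphenyl]-3-[(benzyloxy)methyl]-7-hydroxy-6-methoxy-4-oxo-1,2,3,4-tetrahydronaphthalene-2-carboxylate, via silyl enol ether cycloadduct 17 (not isolated), via methoxy enone 18 (not isolated)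
Conditions: 16 (3 equiv), Tf2NH (10 mol %), CH2Cl2, −78 → −40 °C; then CF3CO2H, wet CH2Cl2, 0 °C, evaporate; then DDQ (1.05 equiv), 1,4-dioxane, 10 °C → rt
Reagents that add atoms: none
Why: Me3SiNTf2, formed from Tf2NH and a little of 16, activates the C4 carbonyl of 11; the diene then bonds through its CH2 terminus to the β-carbon C8a and through its methoxy-bearing terminus to the α-carbon C4a, either in one asynchronous [4+2] event or as a Mukaiyama–Michael addition followed by closure of the resulting C4 enol silane onto the silyloxocarbenium ion, both paths giving C8–C8a and C4a–C5. The closest known reaction type is the Lewis-acid-catalysed Diels–Alder reaction of 1-alkoxy-3-silyloxybutadienes and 2-silyloxydienes with cyclohexenones, followed by acid-induced loss of the alcohol and dehydrogenation to a phenol. Ring A is closed by an intermolecular [4+2] annulation onto the two former alkene carbons, and ring B is never opened. No new stereocentre survives: C4a, C5 and C8a are created in 17 (addition expected anti to the C1 aryl group) but all become sp2 in 19. The selectivity that matters is regiochemical and is secured by matched polarisation: the oxygen substituents of 16 put the largest HOMO coefficient on the CH2 terminus while the ketone makes C8a the electrophilic carbon, so OMe ends on C6 and the silyl enol ether oxygen on C7. Trifluoroacetic acid with a trace of water hydrolyses the enol silane and expels methanol from C5 (β to the new C7 ketone) to give 18, whose C4a–H is α to the C4 ketone and γ to the C7 enone and therefore enolises readily to a dihydroarene. After the acid is stripped off, so that acid-activated DDQ cannot attack the electron-rich pendant ring, one equivalent of DDQ should dehydrogenate this dihydroarene much faster than it abstracts hydride from the doubly benzylic C1–H, which is further deactivated by the C4 acyl group and the C2 ester. C1, C2 and C3 never meet base, so the β-benzyloxy ketone cannot eliminate and C2 and C3 cannot epimerise.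

Step 11
Reactants: 19 methyl (1R,2S,3S)-1-[4-(benzyloxy)-3-methoxyphenyl]-3-[(benzyloxy)methyl]-7-hydroxy-6-methoxy-4-oxo-1,2,3,4-tetrahydronaphthalene-2-carboxylate
Product: 20 methyl (1R,2S,3S)-7-hydroxy-1-(4-hydroxy-3-methoxyphenyl)-3-(hydroxymethyl)-6-methoxy-1,2,3,4-tetrahydronaphthalene-2-carboxylate
Conditions: H2 (3 atm), Pd(OH)2/C, AcOH–EtOAc (1:1), rt → 40 °C
Reagents that add atoms: none
Why: Catalytic hydrogenolysis: 19 holds only two O-benzyl groups (the C7 oxygen is already a free phenol), and both are cleaved while the aryl ketone is reduced through its benzylic alcohol to the methylene, helped by the para hydroxyl on C7. Acetic acid is acidic enough to promote the benzylic C–O cleavage but too weak to lactonise the trans γ-hydroxy ester at these temperatures, and C1–C3 are not touched.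

## Compound list

1 | eugenol (4-allyl-2-methoxyphenol) | COc1cc(CC=C)ccc1O | starting material
2 | 4-allyl-1-(benzyloxy)-2-methoxybenzene | COc1cc(CC=C)ccc1OCc1ccccc1 | intermediate
3 | (E)-but-2-enal (crotonaldehyde) | C/C=C/C=O | starting material
4 | (E)-4-[4-(benzyloxy)-3-methoxyphenyl]but-2-enal | COc1cc(C/C=C/C=O)ccc1OCc1ccccc1 | intermediate
5 | {[(1E,3E)-4-[4-(benzyloxy)-3-methoxyphenyl]buta-1,3-dien-1-yl]oxy}tri(propan-2-yl)silane | COc1cc(/C=C/C=C/O[Si](C(C)C)(C(C)C)C(C)C)ccc1OCc1ccccc1 | intermediate
6 | methyl (E)-4-oxobut-2-enoate | COC(=O)/C=C/C=O | starting material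
7 | methyl (1S,2R,5S,6R)-2-[4-(benzyloxy)-3-methoxyphenyl]-6-formyl-5-{[tri(propan-2-yl)silyl]oxy}cyclohex-3-ene-1-carboxylate (aryl, formyl and silyloxy cis, ester trans to them) | COC(=O)[C@@H]1[C@@H](C=O)[C@@H](O[Si](C(C)C)(C(C)C)C(C)C)C=C[C@H]1c1ccc(OCc2ccccc2)c(OC)c1 | intermediate (not isolated)
8 | methyl (1S,2R,5S,6S)-2-[4-(benzyloxy)-3-methoxyphenyl]-6-(hydroxymethyl)-5-{[tri(propan-2-yl)silyl]oxy}cyclohex-3-ene-1-carboxylate | COC(=O)[C@@H]1[C@@H](CO)[C@@H](O[Si](C(C)C)(C(C)C)C(C)C)C=C[C@H]1c1ccc(OCc2ccccc2)c(OC)c1 | intermediate
9 | methyl (1S,2R,5S,6S)-2-[4-(benzyloxy)-3-methoxyphenyl]-6-[(benzyloxy)methyl]-5-{[tri(propan-2-yl)silyl]oxy}cyclohex-3-ene-1-carboxylate | COC(=O)[C@@H]1[C@@H](COCc2ccccc2)[C@@H](O[Si](C(C)C)(C(C)C)C(C)C)C=C[C@H]1c1ccc(OCc2ccccc2)c(OC)c1 | intermediate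
10 | methyl (1S,2R,5S,6S)-2-[4-(benzyloxy)-3-methoxyphenyl]-6-[(benzyloxy)methyl]-5-hydroxycyclohex-3-ene-1-carboxylate | COC(=O)[C@@H]1[C@@H](COCc2ccccc2)[C@@H](O)C=C[C@H]1c1ccc(OCc2ccccc2)c(OC)c1 | intermediate
11 | methyl (1S,2R,6S)-2-[4-(benzyloxy)-3-methoxyphenyl]-6-[(benzyloxy)methyl]-5-oxocyclohex-3-ene-1-carboxylate (the all-trans 4-aryl-6-(benzyloxymethyl)-5-(methoxycarbonyl)cyclohex-2-enone) | COC(=O)[C@@H]1[C@@H](COCc2ccccc2)C(=O)C=C[C@H]1c1ccc(OCc2ccccc2)c(OC)c1 | intermediate
12 | methoxyacetone (1-methoxypropan-2-one) | COCC(C)=O | starting material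
13 | methyl formate | COC=O | starting material
14 | sodium (Z)-2-methoxy-3-oxobut-1-en-1-olate (delocalised enolate) | [Na+].[O-]/C=C(\OC)C(C)=O | intermediate (not isolated)
15 | (Z)-3,4-dimethoxybut-3-en-2-one | CO/C=C(\OC)C(C)=O | intermediate
16 | (1Z)-1,2-dimethoxy-3-(trimethylsilyloxy)buta-1,3-diene | CO/C=C(\OC)C(=C)O[Si](C)(C)C | intermediate
17 | methyl (1R,2S,3S)-1-[4-(benzyloxy)-3-methoxyphenyl]-3-[(benzyloxy)methyl]-5,6-dimethoxy-4-oxo-7-[(trimethylsilyl)oxy]-1,2,3,4,4a,5,8,8a-octahydronaphthalene-2-carboxylate (C4a, C5 and C8a transient, configuration not defined) | COC(=O)[C@@H]1[C@@H](COCc2ccccc2)C(=O)C2C(OC)C(OC)=C(O[Si](C)(C)C)CC2[C@H]1c1ccc(OCc2ccccc2)c(OC)c1 | intermediate (not isolated)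
18 | methyl (1R,2S,3S)-1-[4-(benzyloxy)-3-methoxyphenyl]-3-[(benzyloxy)methyl]-6-methoxy-4,7-dioxo-1,2,3,4,4a,7,8,8a-octahydronaphthalene-2-carboxylate (C4a and C8a transient, configuration not defined) | COC(=O)[C@@H]1[C@@H](COCc2ccccc2)C(=O)C2C=C(OC)C(=O)CC2[C@H]1c1ccc(OCc2ccccc2)c(OC)c1 | intermediate (not isolated)
19 | methyl (1R,2S,3S)-1-[4-(benzyloxy)-3-methoxyphenyl]-3-[(benzyloxy)methyl]-7-hydroxy-6-methoxy-4-oxo-1,2,3,4-tetrahydronaphthalene-2-carboxylate | COC(=O)[C@@H]1[C@@H](COCc2ccccc2)C(=O)c2cc(OC)c(O)cc2[C@H]1c1ccc(OCc2ccccc2)c(OC)c1 | intermediate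
20 | methyl (1R,2S,3S)-7-hydroxy-1-(4-hydroxy-3-methoxyphenyl)-3-(hydroxymethyl)-6-methoxy-1,2,3,4-tetrahydronaphthalene-2-carboxylate | COC(=O)[C@@H]1[C@@H](CO)Cc2cc(OC)c(O)cc2[C@H]1c1ccc(O)c(OC)c1 | target

## Step count and least certain steps

Total: 11 steps. Longest linear sequence: 9 steps (steps 1 to 7, 10 and 11); steps 8 and 9 form the two-step diene branch that joins at step 10.

**Step 10 (key step).** The most likely failure is sluggish or diverted bond formation. A cyclohexenone without an extra activating group is a weak dienophile, so acid-induced decomposition of the electron-rich diene, or conjugate addition without the second ring closure, may outrun the annulation. In the oxidation stage, hydride abstraction from the doubly benzylic C1–H could compete if the dihydroarene is slow to form.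

Fallback, setting out from 11 and 12 and returning at 19: the methoxy diene is replaced by a far more nucleophilic amino-siloxy diene, so that no acid catalyst is needed for the cycloaddition. 12 is condensed with Me2NCH(OMe)2 at its methoxy-bearing methylene to give (Z)-4-(dimethylamino)-3-methoxybut-3-en-2-one F1. F1 is converted with KN(SiMe3)2 and tBuMe2SiCl into (1Z)-3-{[tert-butyl(dimethyl)silyl]oxy}-2-methoxy-N,N-dimethylbuta-1,3-dien-1-amine F2. Heating F2 with 11 in toluene should give the amino cycloadduct F3 with the same regiochemistry (CH2 terminus to C8a). Aqueous trifluoroacetic acid then removes the silyl group and expels dimethylamine to give 18, which is dehydrogenated with DDQ to 19 as in step 10.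

**Step 4.** Three processes may go wrong: hydrolysis of the silyl dienol ether in the aqueous acidic medium before it reacts, conjugate addition without ring closure, and insufficient endo or facial selectivity. An exo adduct has the wrong relative configuration at C1, which cannot be repaired later.

Fallback, setting out from 5 and returning at 8: the aldehyde is replaced by a chelating imide and the amine catalyst by an anhydrous chiral Lewis acid. Monomethyl fumarate is acylated onto oxazolidin-2-one (pivaloyl chloride, Et3N, LiCl) to give methyl (E)-4-oxo-4-(2-oxo-1,3-oxazolidin-3-yl)but-2-enoate F4. F4 should undergo a Cu(OTf)2/tert-butyl-bis(oxazoline)-catalysed Diels–Alder reaction with 5 in CH2Cl2; the ligand enantiomer is chosen from the square-planar chelate model to expose the same face. This gives the imide cycloadduct F5, configured as 7. NaBH4 in THF–H2O reduces the N-acyl oxazolidinone selectively to the primary alcohol 8, leaving the methyl ester.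

**Step 11.** The reduction may stall at the benzylic alcohol. If a stronger acid is then used, lactonisation of the γ-hydroxy ester, or elimination to a C3=C4 alkene followed by rehydrogenation, could erode C3.

Fallback, setting out from 19 and returning at 20: the deoxygenation is separated from the deprotection. Ionic hydrogenation (Et3SiH, CF3CO2H, CH2Cl2, 0 °C) reduces the para-hydroxyaryl ketone to methyl (1R,2S,3S)-1-[4-(benzyloxy)-3-methoxyphenyl]-3-[(benzyloxy)methyl]-7-hydroxy-6-methoxy-1,2,3,4-tetrahydronaphthalene-2-carboxylate F6 while the primary alcohol is still benzylated and cannot lactonise. Neutral hydrogenolysis (H2, Pd/C, EtOAc–MeOH) then removes both benzyl groups to give 20.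

**Step 5.** The Brønsted acid may cause loss or migration of the allylic silyl group, or lactonisation of the γ-hydroxy ester.

Fallback, setting out from 7 (isolated after the cycloaddition of step 4 instead of being reduced) and returning at 9: the alcohol stage is bypassed by reductive etherification of the aldehyde with BnOSiMe3 and Et3SiH under FeCl3 catalysis in CH3CN at 0 °C, which gives 9 directly (no new compound, F0).

## Further compounds

F1 | step 10 | (Z)-4-(dimethylamino)-3-methoxybut-3-en-2-one | CN(C)/C=C(\OC)C(C)=O
F2 | step 10 | (1Z)-3-{[tert-butyl(dimethyl)silyl]oxy}-2-methoxy-N,N-dimethylbuta-1,3-dien-1-amine | CN(C)/C=C(\OC)C(=C)O[Si](C)(C)C(C)(C)C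
F3 | step 10 | methyl (1R,2S,3S)-1-[4-(benzyloxy)-3-methoxyphenyl]-3-[(benzyloxy)methyl]-7-{[tert-butyl(dimethyl)silyl]oxy}-5-(dimethylamino)-6-methoxy-4-oxo-1,2,3,4,4a,5,8,8a-octahydronaphthalene-2-carboxylate (C4a, C5 and C8a not defined) | COC(=O)[C@@H]1[C@@H](COCc2ccccc2)C(=O)C2C(N(C)C)C(OC)=C(O[Si](C)(C)C(C)(C)C)CC2[C@H]1c1ccc(OCc2ccccc2)c(OC)c1
F4 | step 4 | methyl (E)-4-oxo-4-(2-oxo-1,3-oxazolidin-3-yl)but-2-enoate | COC(=O)/C=C/C(=O)N1CCOC1=O
F5 | step 4 | methyl 2-[4-(benzyloxy)-3-methoxyphenyl]-6-[(2-oxo-1,3-oxazolidin-3-yl)carbonyl]-5-{[tri(propan-2-yl)silyl]oxy}cyclohex-3-ene-1-carboxylate, configured as 7 at the four ring stereocentres | COC(=O)[C@@H]1[C@@H](C(=O)N2CCOC2=O)[C@@H](O[Si](C(C)C)(C(C)C)C(C)C)C=C[C@H]1c1ccc(OCc2ccccc2)c(OC)c1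
F6 | step 11 | methyl (1R,2S,3S)-1-[4-(benzyloxy)-3-methoxyphenyl]-3-[(benzyloxy)methyl]-7-hydroxy-6-methoxy-1,2,3,4-tetrahydronaphthalene-2-carboxylate | COC(=O)[C@@H]1[C@@H](COCc2ccccc2)Cc2cc(OC)c(O)cc2[C@H]1c1ccc(OCc2ccccc2)c(OC)c1
F0 | step 5 | none | none
A1 | alternative 1 | methyl 2-{[5-(benzyloxy)-2-[(E)-(hydroxyimino)methyl]-4-methoxyphenyl][4-(benzyloxy)-3-methoxyphenyl]methyl}but-3-enoate, C1 and C2 configured as in the target | COC(=O)[C@H](C=C)[C@H](c1ccc(OCc2ccccc2)c(OC)c1)c1cc(OCc2ccccc2)c(OC)cc1/C=N/O
A2 | alternative 1 | all-trans isoxazoline-fused tetralin: methyl 7-(benzyloxy)-1-[4-(benzyloxy)-3-methoxyphenyl]-6-methoxytetralin-2-carboxylate with a C4=N–O–CH2–C3 isoxazoline ring fused across C3–C4 | COC(=O)[C@@H]1[C@H]2CON=C2c2cc(OC)c(OCc3ccccc3)cc2[C@H]1c1ccc(OCc2ccccc2)c(OC)c1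
A3 | alternative 2 | tert-butyl (E)-4-[4-(benzyloxy)-5-methoxy-2-(4,4,5,5-tetramethyl-1,3,2-dioxaborolan-2-yl)phenyl]but-2-enoate | CC(C)(C)OC(=O)/C=C/Cc1cc(OC)c(OCc2ccccc2)cc1B1OC(C)(C)C(C)(C)O1
A4 | alternative 2 | methyl 3-[4-(benzyloxy)-3-methoxyphenyl]prop-2-ynoate | COC(=O)C#Cc1ccc(OCc2ccccc2)c(OC)c1
A5 | alternative 2 | methyl 7-(benzyloxy)-1-[4-(benzyloxy)-3-methoxyphenyl]-3-(2-tert-butoxy-2-oxoethyl)-6-methoxy-3,4-dihydronaphthalene-2-carboxylate, C3 as in the target | COC(=O)C1=C(c2ccc(OCc3ccccc3)c(OC)c2)c2cc(OCc3ccccc3)c(OC)cc2C[C@@H]1CC(=O)OC(C)(C)C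
A6 | alternative 3 | 6-(benzyloxy)-1-[4-(benzyloxy)-3-methoxyphenyl]-5-methoxy-1,3-dihydrobenzo[c]thiophene 2,2-dioxide (racemic at C1) | COc1cc2c(cc1OCc1ccccc1)C(c1ccc(OCc3ccccc3)c(OC)c1)S(=O)(=O)C2
A7 | alternative 3 | (5S)-5-{[(1S,2R,5S)-5-methyl-2-(propan-2-yl)cyclohexyl]oxy}furan-2(5H)-one | O=C1C=C[C@@H](O[C@H]2C[C@@H](C)CC[C@@H]2C(C)C)O1
A8 | alternative 3 | all-cis lactone acetal of 7-(benzyloxy)-1-[4-(benzyloxy)-3-methoxyphenyl]-6-methoxytetralin: lactone carbonyl on C2, (1S,2R,5S)-menthyloxy acetal carbon on C3 | O=C3[C@H]1[C@@H]([C@@H](O[C@H]4C[C@@H](C)CC[C@@H]4C(C)C)O3)Cc2cc(OC)c(OCc4ccccc4)cc2[C@H]1c1ccc(OCc2ccccc2)c(OC)c1
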